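**Retrosynthetic overview**
1. The strategy rests on the quaternary carbon C9 of ring B, which lies between the methines C8 and C10 and carries the arylmethyl carbon C11. The cis methyl groups on C8 and C9 can be tied together as one gamma-lactone (C=O on C9, OCH2 on C8).
2. End game: the aminohydroxyquinone comes from a 2,5-dimethoxyquinone and this from a 2,3,5,6-tetramethoxyaryl ring (oxidation, selective saponification, amine exchange); the two methyl groups come from the lactone carbons.
3. Key convergent disconnection C9–C11: enolate of the cis-fused tricyclic lactone plus 2,3,5,6-tetramethoxybenzyl bromide (from 1,2,4,5-tetramethoxybenzene).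
4. Ring B is built onto preformed ring A by an endo Diels–Alder reaction of 6,6-dimethyl-1-vinylcyclohexene with the (5S)-menthyloxybutenolide, which sets C8, C9 and C10; the lactone ring comes from the dienophile.

Key step: step 10

**Remarks**
- Numbering: C1–C10 are the decalin carbons (C4 gem-dimethyl, C5=C6, C8 and C9 methyl-bearing, C10 ring-fusion CH) and C11 is the arylmethyl carbon; the target is (8S,9R,10S).
- Assumption: the (5S) acetal 9 is taken to be the epimer that crystallises with (+)-menthol, as the mirror image of the behaviour of the (−)-menthol series.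

**Route**

Step 1
Reactants: 1 2,2-dimethylcyclohexanone
Product: 3 6,6-dimethylcyclohex-1-en-1-yl trifluoromethanesulfonate, via lithium enolate 2 (not isolated)
Conditions: LiN(iPr)2, THF, −78 °C; PhNTf2, −78 °C to rt
Reagents that add atoms: N-phenylbis(trifluoromethanesulfonimide), O=S(=O)(N(c1ccccc1)S(=O)(=O)C(F)(F)F)C(F)(F)F
Why: Deprotonation can occur only on the CH2 side of the ketone because the other alpha carbon is quaternary, and O-sulfonylation of the enolate gives a single enol triflate (enol triflate formation).

Step 2
Reactants: 3 6,6-dimethylcyclohex-1-en-1-yl trifluoromethanesulfonate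
Product: 4 6,6-dimethyl-1-vinylcyclohexene
Conditions: CH2=CHSnBu3, Pd(PPh3)4 (cat.), LiCl, THF, reflux; aq. KF work-up
Reagents that add atoms: tributyl(vinyl)stannane, C=C[Sn](CCCC)(CCCC)CCCC
Why: Stille cross-coupling of a vinyl triflate with a vinylstannane (oxidative addition to zerovalent palladium, chloride-assisted transmetalation, reductive elimination) should give the 1,3-diene with the double bonds in fixed positions.

Step 3
Reactants: 5 furfural
Product: 7 5-hydroxy-2(5H)-furanone (racemic), via furan endoperoxide 6 (not isolated)
Conditions: O2, visible light, rose bengal (C20H2Cl4I4Na2O5, cat.), MeOH, rt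
Reagents that add atoms: oxygen, O=O
Why: Dye-sensitised photooxygenation: singlet oxygen adds across C2/C5 of the furan in a [4+2] cycloaddition, and methanol attacks the formyl group of the endoperoxide, which fragments with loss of methyl formate to the hydroxybutenolide.

Step 4
Reactants: 7 5-hydroxy-2(5H)-furanone; 8 (+)-menthol
Product: 9 (5S)-5-[(1S,2R,5S)-menthyloxy]-2(5H)-furanone
Conditions: 4-MeC6H4SO3H·H2O (cat.), PhMe, reflux (Dean–Stark); crystallise from hexanes, re-equilibrate the mother liquor with the same acid and recrystallise
Reagents that add atoms: none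
Why: Acid-catalysed acetalisation of the cyclic hemiacetal gives both C5 epimers in equilibrium, and crystallisation with acid re-equilibration should funnel the material into the crystalline (5S) epimer (crystallisation-induced diastereomer transformation), which fixes the acetal stereocentre.

Step 5
Reactants: 4 6,6-dimethyl-1-vinylcyclohexene; 9 (5S)-5-menthyloxy-2(5H)-furanone
Product: 10 menthyloxy lactone adduct (8S,9R,10S; acetal carbon S; H8, H9 and H10 all cis; lactone C=O on C9, acetal carbon on C8)
Conditions: 4 (2 equiv), PhMe, 120 °C, sealed tube, 2,6-di-tert-butyl-4-methylphenol (trace)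
Reagents that add atoms: none
Why: Thermal normal-electron-demand Diels–Alder reaction in which the unhindered vinyl terminus C7 bonds to the beta carbon of the butenolide (future C8) and the ring terminus C10 to the alpha carbon (future C9), as for 1-alkyl-type dienes; addition anti to the menthyloxy group fixes C8 and C9, and the endo position of the lactone carbonyl under the diene places H10 cis to H9.

Step 6
Reactants: 10 menthyloxy lactone adduct
Product: 13 cis-fused tricyclic lactone (3aS,9aS,9bR)-6,6-dimethyl-3a,4,6,7,8,9,9a,9b-octahydronaphtho[1,2-c]furan-1(3H)-one, via aldehyde carboxylate 11 (not isolated), via hydroxy carboxylate 12 (not isolated)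
Conditions: NaBH4, NaOH, EtOH/H2O, 0 °C to rt; then 2 M HCl to pH 1, rt
Reagents that add atoms: none
Why: Hydroxide opens the acyl acetal at the C9 carbonyl, the hemiacetal on C8 collapses to the aldehyde with loss of menthoxide, NaBH4 reduces this aldehyde as it forms (faster than its enolisation toward C8), and acidification closes the cis gamma-hydroxy acid, so the carbonyl stays on C9 and the former acetal carbon becomes the OCH2 on C8 (reductive removal of the auxiliary) without touching C8, C9 or C10.

Step 7
Reactants: 14 1,2,4,5-tetramethoxybenzene
Product: 16 2,3,5,6-tetramethoxybenzaldehyde, via aryllithium 15 (not isolated)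
Conditions: nBuLi, THF, 0 °C to rt; DMF, 0 °C to rt; H2O
Reagents that add atoms: N,N-dimethylformamide, CN(C)C=O
Why: Directed ortho-lithiation at one of the two equivalent ring positions, each flanked by two methoxy groups, followed by formylation of the aryllithium with DMF.

Step 8
Reactants: 16 2,3,5,6-tetramethoxybenzaldehyde
Product: 17 (2,3,5,6-tetramethoxyphenyl)methanol
Conditions: NaBH4, MeOH, 0 °C
Reagents that add atoms: none
Why: Borohydride reduction of an aromatic aldehyde to the benzylic alcohol, with no competing functionality.

Step 9
Reactants: 17 (2,3,5,6-tetramethoxyphenyl)methanol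
Product: 18 2,3,5,6-tetramethoxybenzyl bromide
Conditions: PBr3, CH2Cl2, 0 °C; used freshly prepared
Reagents that add atoms: phosphorus tribromide, BrP(Br)Br
Why: Conversion of a benzylic alcohol into the bromide through its phosphite ester and bromide displacement, which is fast for an electron-rich benzylic carbon.

Step 10
Reactants: 13 cis-fused tricyclic lactone; 18 2,3,5,6-tetramethoxybenzyl bromide
Product: 20 C9-benzylated tricyclic lactone (2,3,5,6-tetramethoxybenzyl group on C9 on the face of H8/H10; lactone still cis-fused), via lithium enolate 19 (not isolated)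
Conditions: LiN(iPr)2, THF, −78 °C; 18 (1.5 equiv), 1,3-dimethyltetrahydropyrimidin-2(1H)-one (DMPU), −78 to −20 °C
Reagents that add atoms: none
Why: LiN(iPr)2 abstracts H9, the single alpha proton of lactone 13, and the lithium enolate 19 attacks the CH2Br carbon of 18 in an SN2 C-alkylation that forges C9–C11. The closest known reaction type is the alkylation of ring-fusion enolates of cis-fused bicyclic gamma-lactones with benzylic halides to create quaternary carbons. No ring is formed, so no mode of ring closure applies; the step builds one C–C bond and one stereocentre. C9 is controlled by the lactone ring: because its OCH2 arm is anchored on C8, the enolate plane has the C8–C7 bond and the body of ring B on one face and only H8 and H10 on the other, so the bromide enters on the open face anti to C7, which keeps the five-membered lactone cis-fused and puts the arylmethyl group cis to H8 and H10. The only selectivity required is this facial one, since there is a single enolisable position and a soft benzylic bromide alkylates on carbon. Reactivity at the crowded centre is secured by the rigid cyclic enolate, which cannot twist out of conjugation or suffer allylic strain as an open-chain ester enolate would, and by the electron-rich, strongly SN2-active bromide used in excess with DMPU.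

Step 11
Reactants: 20 C9-benzylated tricyclic lactone
Product: 21 lactol (hemiacetal carbon on C9, mixture of anomers)
Conditions: iBu2AlH, CH2Cl2, −78 °C; aq. KNaC4H4O6
Reagents that add atoms: none
Why: Partial reduction of a gamma-lactone, in which the tetrahedral aluminium alkoxide is stable at −78 °C and the neopentyl-type carbonyl is too hindered for a second hydride delivery.

Step 12
Reactants: 21 lactol
Product: 23 9-methyl-8-hydroxymethyl compound (new methyl on C9 cis to the CH2OH on C8), via hydrazone 22 (not isolated)
Conditions: N2H4·H2O, diethylene glycol, 130 °C; then KOH, 200 °C with removal of H2O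
Reagents that add atoms: none
Why: Wolff–Kishner reduction (Huang-Minlon conditions) of the ring-opened hydroxy aldehyde form of the lactol: the C9 aldehyde gives the hydrazone, which loses N2 under base to leave the methyl group, and quaternary C9 has no epimerisable hydrogen.

Step 13
Reactants: 23 9-methyl-8-hydroxymethyl compound
Product: 24 primary methanesulfonate of 23
Conditions: MsCl, Et3N, CH2Cl2, 0 °C
Reagents that add atoms: methanesulfonyl chloride, CS(=O)(=O)Cl
Why: Sulfonylation of the primary alcohol via the sulfene is fast at 0 °C and leaves the arene and alkene untouched.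

Step 14
Reactants: 24 primary methanesulfonate
Product: 25 8,9-dimethyl tetramethoxyarene (8S,9R,10S; 2,3,5,6-tetramethoxybenzyl on C9)
Conditions: LiEt3BH, THF, 0 °C to reflux
Reagents that add atoms: none
Why: SN2 hydride displacement of a primary, beta-branched (not neopentyl) sulfonate gives the C8 methyl group without touching the C8 stereocentre.

Step 15
Reactants: 25 8,9-dimethyl tetramethoxyarene
Product: 26 3-substituted 2,5-dimethoxy-1,4-benzoquinone
Conditions: (NH4)2Ce(NO3)6, MeCN/H2O, 0 °C
Reagents that add atoms: water, O
Why: Oxidative demethylation by tetravalent cerium (two one-electron oxidations, water adding at the ipso carbons with loss of methanol); the two possible para pairs are equivalent by the symmetry of the ring, and the arene is oxidised much faster than the trisubstituted alkene.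

Step 16
Reactants: 26 2,5-dimethoxyquinone
Product: 27 2-hydroxy-5-methoxy-3-substituted 1,4-benzoquinone
Conditions: KOH, MeOH/H2O, rt; then 1 M HCl
Reagents that add atoms: potassium hydroxide, [K+].[OH-]
Why: Addition–elimination of hydroxide at C2: the 2-methoxy group is twisted out of the quinone plane by the C3 substituent and is the less stabilised vinylogous ester, and the vinylogous carboxylate formed resists a second hydrolysis (regioselective saponification known for 3-alkyl-2,5-dimethoxybenzoquinones); the regiochemistry should be confirmed before step 17.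

Step 17
Reactants: 27 2-hydroxy-5-methoxyquinone; 28 3-methylbutan-1-amine
Product: 29 nakijiquinone M
Conditions: 28 (3 equiv), EtOH, rt to 40 °C; dilute acid work-up
Reagents that add atoms: none
Why: The only remaining vinylogous ester carbon, C5, undergoes addition–elimination with the primary amine to give the vinylogous amide, the ionised 2-hydroxy group being inert (methoxy–amine exchange on hydroxymethoxyquinones); no stereocentre is involved.

**Compound list**
1 | 2,2-dimethylcyclohexanone | CC1(C)CCCCC1=O | starting material
2 | lithium 6,6-dimethylcyclohex-1-en-1-olate | [Li+].[O-]C1=CCCCC1(C)C | intermediate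
3 | 6,6-dimethylcyclohex-1-en-1-yl trifluoromethanesulfonate | CC1(C)CCCC=C1OS(=O)(=O)C(F)(F)F | intermediate
4 | 6,6-dimethyl-1-vinylcyclohexene | C=CC1=CCCCC1(C)C | intermediate
5 | furfural | O=Cc1ccco1 | starting material
6 | furan endoperoxide, 2,3,7-trioxabicyclo[2.2.1]hept-5-ene-1-carbaldehyde | O=CC12C=CC(OO1)O2 | intermediate
7 | 5-hydroxy-2(5H)-furanone (racemic) | OC1OC(=O)C=C1 | intermediate
8 | (+)-menthol, (1S,2R,5S) | CC(C)[C@H]1CC[C@H](C)C[C@@H]1O | starting material
9 | (5S)-5-[(1S,2R,5S)-menthyloxy]-2(5H)-furanone | CC(C)[C@H]1CC[C@H](C)C[C@@H]1O[C@H]2OC(=O)C=C2 | intermediate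
10 | Diels–Alder adduct, cis-fused menthyloxy lactone (8S,9R,10S, acetal S; H8, H9, H10 all cis) | O=C1O[C@H](O[C@H]2C[C@@H](C)CC[C@@H]2C(C)C)[C@H]3CC=C4C(C)(C)CCC[C@H]4[C@@H]13 | intermediate
11 | sodium salt of the ring-opened aldehyde acid (CO2Na on C9, CHO on C8) | [Na+].[O-]C(=O)[C@H]1[C@@H](C=O)CC=C2C(C)(C)CCC[C@@H]12 | intermediate
12 | sodium salt of the hydroxy acid (CO2Na on C9, CH2OH on C8) | [Na+].[O-]C(=O)[C@H]1[C@@H](CO)CC=C2C(C)(C)CCC[C@@H]12 | intermediate
13 | (3aS,9aS,9bR)-6,6-dimethyl-3a,4,6,7,8,9,9a,9b-octahydronaphtho[1,2-c]furan-1(3H)-one (cis-fused lactone, H8, H9, H10 all cis) | O=C1OC[C@H]2CC=C3C(C)(C)CCC[C@H]3[C@@H]12 | intermediate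
14 | 1,2,4,5-tetramethoxybenzene | COc1cc(OC)c(OC)cc1OC | starting material
15 | (2,3,5,6-tetramethoxyphenyl)lithium | [Li]c1c(OC)c(OC)cc(OC)c1OC | intermediate
16 | 2,3,5,6-tetramethoxybenzaldehyde | COc1cc(OC)c(OC)c(C=O)c1OC | intermediate
17 | (2,3,5,6-tetramethoxyphenyl)methanol | COc1cc(OC)c(OC)c(CO)c1OC | intermediate
18 | 2,3,5,6-tetramethoxybenzyl bromide | COc1cc(OC)c(OC)c(CBr)c1OC | intermediate
19 | lithium enolate of lactone 13 (C9=C(OLi)O) | [Li+].[O-]C1=C2[C@@H]3CCCC(C)(C)C3=CC[C@@H]2CO1 | intermediate
20 | C9-(2,3,5,6-tetramethoxybenzyl) cis-fused lactone (arylmethyl cis to H8 and H10) | COc1cc(OC)c(OC)c(C[C@@]2(C(=O)O4)[C@@H]3CCCC(C)(C)C3=CC[C@@H]2C4)c1OC | intermediate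
21 | lactol of 20 (anomeric mixture) | COc1cc(OC)c(OC)c(C[C@@]2(C(O)O4)[C@@H]3CCCC(C)(C)C3=CC[C@@H]2C4)c1OC | intermediate
22 | hydrazone of the C9 aldehyde (CH2OH on C8) | COc1cc(OC)c(OC)c(C[C@@]2(C=NN)[C@@H]3CCCC(C)(C)C3=CC[C@@H]2CO)c1OC | intermediate
23 | 9-methyl-8-hydroxymethyl tetramethoxyarene | COc1cc(OC)c(OC)c(C[C@@]2(C)[C@@H]3CCCC(C)(C)C3=CC[C@@H]2CO)c1OC | intermediate
24 | methanesulfonate of 23 | COc1cc(OC)c(OC)c(C[C@@]2(C)[C@@H]3CCCC(C)(C)C3=CC[C@@H]2COS(C)(=O)=O)c1OC | intermediate
25 | (8S,9R,10S)-8,9-dimethyl tetramethoxyarene | COc1cc(OC)c(OC)c(C[C@@]2(C)[C@@H]3CCCC(C)(C)C3=CC[C@@H]2C)c1OC | intermediate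
26 | 2,5-dimethoxy-3-(decalinylmethyl)-1,4-benzoquinone | COC1=CC(=O)C(OC)=C(C[C@@]2(C)[C@@H]3CCCC(C)(C)C3=CC[C@@H]2C)C1=O | intermediate
27 | 2-hydroxy-5-methoxy-3-(decalinylmethyl)-1,4-benzoquinone | COC1=CC(=O)C(O)=C(C[C@@]2(C)[C@@H]3CCCC(C)(C)C3=CC[C@@H]2C)C1=O | intermediate
28 | 3-methylbutan-1-amine | CC(C)CCN | starting material
29 | nakijiquinone M, 2-hydroxy-5-(3-methylbutylamino)-3-{[(1R,2S,8aS)-1,2,5,5-tetramethyl-1,2,3,5,6,7,8,8a-octahydronaphthalen-1-yl]methyl}-1,4-benzoquinone | CC(C)CCNC1=CC(=O)C(O)=C(C[C@@]2(C)[C@@H]3CCCC(C)(C)C3=CC[C@@H]2C)C1=O | target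

**Step count**
Total: 17 steps. Longest linear sequence: 12 steps (steps 1, 2, 5, 6, 10–17, or equally 3, 4, 5, 6, 10–17).

**Steps most likely to fail**

1. Step 10 (key alkylation). The enolate carbon is shielded by C1/C10 and the electrophile is di-ortho-substituted, so conversion may stall; the enolate may then be consumed by proton return or self-condensation on warming, and some attack on the other face cannot be excluded. Fallback: set out from 13 and add its enolate 19 at −78 °C to aldehyde 16, a carbonyl addition that is less sensitive to crowding than the SN2 step. This should give the beta-hydroxy lactone F1 (epimers at C11). Ionic deoxygenation of its electron-rich benzylic alcohol (Et3SiH, BF3·OEt2, CH2Cl2, −78 °C) returns to the route at 20.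

2. Step 5 (Diels–Alder). The two alkyl groups of the diene direct in opposite senses, so the regiochemistry may leak; exo addition would invert C10 relative to C8/C9, and the slow thermal reaction may lose diene to polymerisation. Fallback: set out from 4 and use maleic anhydride, a far more reactive dienophile with no regiochemical issue in the cycloaddition, to give the racemic endo anhydride F2. Methanolysis at the less hindered C8 carbonyl (MeOH, Et3N, 4-(dimethylamino)pyridine cat.) gives the half-ester F3 (CO2Me on C8, CO2H on C9), whose enantiomers are separated by preparative chromatography on a chiral stationary phase. Reduction of the ester in the presence of the lithium carboxylate (LiBH4, THF) and acid lactonisation return to the route at 13.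

3. Step 12 (Wolff–Kishner on the lactol). Hydrazone formation at the neopentyl-type aldehyde may be incomplete or diverted to the azine, nitrogen loss may be slow in the crowded environment, and aryl methyl ethers may be partly cleaved at 200 °C. Fallback: set out from 20 and reduce it with LiAlH4 to the diol F4. Both carbinols are converted into the bis(S-methyl xanthate) F5 (NaH, CS2, MeI, THF), and radical deoxygenation (Bu3SnH, 2,2'-azobis(2-methylpropionitrile), xylene, 140 °C; Barton–McCombie) returns to the route at 25, bypassing steps 11 to 14.

**Further compounds**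
F1 | step 10 | beta-hydroxy lactone from the aldol addition of 19 to 16 (C11 carbinol, epimeric mixture) | COc1cc(OC)c(OC)c(C(O)[C@@]2(C(=O)O4)[C@@H]3CCCC(C)(C)C3=CC[C@@H]2C4)c1OC
F2 | step 5 | racemic endo anhydride from 4 and maleic anhydride (H8, H9, H10 all cis; wanted enantiomer drawn) | O=C1OC(=O)[C@H]2CC=C3C(C)(C)CCC[C@H]3[C@@H]12
F3 | step 5 | half-ester with CO2Me on C8 and CO2H on C9 (racemic as formed; wanted enantiomer drawn) | COC(=O)[C@H]1CC=C2C(C)(C)CCC[C@H]2[C@H]1C(=O)O
F4 | step 12 | 8,9-bis(hydroxymethyl) diol from 20 | COc1cc(OC)c(OC)c(C[C@@]2(CO)[C@@H]3CCCC(C)(C)C3=CC[C@@H]2CO)c1OC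
F5 | step 12 | bis(S-methyl xanthate) of F4 | COc1cc(OC)c(OC)c(C[C@@]2(COC(=S)SC)[C@@H]3CCCC(C)(C)C3=CC[C@@H]2COC(=S)SC)c1OC
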